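**Plan**

- Cuts, in retrosynthetic order: the O7–CH3 bond; the C6–O and C8–O bonds of ring A together (back to C–Br, then C–H); ring C at O1–C2 and C4–C4a; the C2–C3 bond between the aroyl carbon of ring B and the methoxy-bearing carbon.
- Enabling feature: C6 and C8 are the two CH positions of a 5,7-dihydroxylated, phloroglucinol-derived ring A. Each is ortho/para to both phenols, so bromine enters exactly there and methoxide can replace it once the flavone exists.
- Forward order: ring B is joined to the C3–OMe unit in a β-keto ester; ring C, the only ring made, is closed onto phloroglucinol (ring A); C6 and C8 are brominated and then doubly methoxylated; O7 is methylated last while the chelated 5-OH stays free.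
- Stereochemistry: the target has no stereocentre and no stereogenic double bond; the one racemic centre of the keto ester vanishes when ring C becomes aromatic.

Key step: step 4

Assumption (chemistry): in the two twofold substitutions the half-reacted flavone is drawn as the isomer that has reacted at C6; the C8-first isomer would form alongside it and converge on the same product.

**Route**

Step 1
Reactants: 1 ethyl methoxyacetate; 2 2,5-dimethoxybenzoyl chloride
Product: 4 racemic ethyl 3-(2,5-dimethoxyphenyl)-2-methoxy-3-oxopropanoate, via lithium enolate 3 (not isolated)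
Conditions: LiN(iPr)2 (2.1 equiv), 1 (2.1 equiv), THF, −78 °C; then 2 (1.0 equiv) in THF, −78 → 0 °C; aq NH4Cl
Reagents that add atoms: none
Why: Crossed Claisen acylation of a preformed ester enolate by an aroyl chloride, in which the second equivalent of enolate takes up the acidic proton of the product keto ester and so stops further acylation; the new α-stereocentre is uncontrolled (racemic, enolisable) and is erased in step 2.

Step 2
Reactants: 4 racemic ethyl 3-(2,5-dimethoxyphenyl)-2-methoxy-3-oxopropanoate; 5 phloroglucinol
Product: 7 5,7-dihydroxy-3,2',5'-trimethoxyflavone, via aryl diketone 6 (not isolated)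
Conditions: 5 (anhydrous, 1 equiv), 4 (2 equiv), neat melt, 240 °C, N2 stream, EtOH and H2O distilled off
Reagents that add atoms: none
Why: Mentzer pyrone synthesis, in which the keto ester loses ethanol in the neutral melt and acylates a ring carbon of the highly nucleophilic phloroglucinol (directly or by O-acylation and thermal Fries shift) to the o-hydroxyaryl 1,3-diketone 6, whose phenol then adds to the aroyl carbonyl and dehydrates to the pyranone, the absence of acid disfavouring Pechmann closure to a coumarin and the symmetry of phloroglucinol making the acylation site immaterial.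

Step 3
Reactants: 7 5,7-dihydroxy-3,2',5'-trimethoxyflavone
Product: 9 6,8-dibromo-5,7-dihydroxy-3,2',5'-trimethoxyflavone, via 6-bromoflavone 8 (not isolated)
Conditions: NBS (2.1 equiv), DMF, 0 °C → rt, dark; aq Na2S2O3
Reagents that add atoms: N-bromosuccinimide, O=C1CCC(=O)N1Br
Why: Electrophilic aromatic bromination, for which C6 and C8 are each ortho/para to the two free phenols of ring A and far more nucleophilic than the acceptor-substituted dimethoxyphenyl ring B, while C3 is blocked by its methoxy group, so two equivalents of NBS should stop at the 6,8-dibromide.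

Step 4
Reactants: 9 6,8-dibromo-5,7-dihydroxy-3,2',5'-trimethoxyflavone; 10 sodium methoxide
Product: 12 5,7-dihydroxy-3,6,8,2',5'-pentamethoxyflavone, via 8-bromo-6-methoxyflavone 11 (not isolated)
Conditions: NaOMe (12 equiv, 25 wt% in MeOH), CuBr (0.4 equiv), dry DMF, 110 °C, N2; then aq HCl to pH 3
Reagents that add atoms: sodium methoxide (compound 10), C[O-].[Na+]
Why: Excess methoxide converts 9 into its 5,7-diphenoxide and CuBr into a methoxide complex of monovalent copper, which inserts into a C–Br bond (oxidative addition to an aryl species of trivalent copper, or the equivalent four-centre exchange) and then releases the aryl methyl ether by C–O reductive elimination, returning monovalent copper; the cycle runs once at C6 and once at C8, through the half-exchanged flavone 11. The closest known reaction type is the Ullmann-type copper-promoted methanolysis of aryl bromides, which is established for 6,8-dibromo-5,7-dihydroxyflavones bearing free phenols. No ring is closed and no stereocentre is created, so there is no closure mode or stereocontrol to assign; the two aryl C–O bonds are the only bonds formed. The selectivity needed is substitution over hydrodebromination and over attack of methoxide on ring C: a dry, oxygen-free medium and a large excess of methoxide favour C–O coupling, and the two phenoxide charges on ring A make C2 of the pyranone a poor acceptor. Should ring C nevertheless open and reclose under base (Wessely–Moser-type exchange of C6 and C8), the outcome is unchanged, because both positions carry the same substituent in 9 and in 12. The three methyl ethers already present (C3, C2', C5') are inert to methoxide.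

Step 5
Reactants: 12 5,7-dihydroxy-3,6,8,2',5'-pentamethoxyflavone
Product: 13 grantioidinin (5-hydroxy-3,6,7,8,2',5'-hexamethoxyflavone)
Conditions: MeI (1.1 equiv), K2CO3 (1.1 equiv), acetone, 40 °C; dilute HCl work-up
Reagents that add atoms: iodomethane, CI
Why: Williamson ether synthesis under chelation control, in which the 7-OH is a vinylogous acid para to the C4 carbonyl and is ionised first by K2CO3, whereas the 5-OH is held in a hydrogen bond to C4=O and is neither deprotonated nor nucleophilic at this temperature, so one equivalent of iodomethane should alkylate O7 only.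

**Compound list**

1 | ethyl methoxyacetate | CCOC(=O)COC | starting material
2 | 2,5-dimethoxybenzoyl chloride | COc1ccc(OC)c(C(=O)Cl)c1 | starting material
3 | lithium enolate of ethyl methoxyacetate (chelated geometry, OLi cis to OMe) | CCO/C(O[Li])=C/OC | intermediate
4 | racemic ethyl 3-(2,5-dimethoxyphenyl)-2-methoxy-3-oxopropanoate | CCOC(=O)C(OC)C(=O)c1cc(OC)ccc1OC | intermediate
5 | phloroglucinol (benzene-1,3,5-triol) | Oc1cc(O)cc(O)c1 | starting material
6 | racemic 1-(2,5-dimethoxyphenyl)-2-methoxy-3-(2,4,6-trihydroxyphenyl)propane-1,3-dione | COc1ccc(OC)c(C(=O)C(OC)C(=O)c2c(O)cc(O)cc2O)c1 | intermediate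
7 | 5,7-dihydroxy-3,2',5'-trimethoxyflavone | COc1ccc(OC)c(-c2oc3cc(O)cc(O)c3c(=O)c2OC)c1 | intermediate
8 | 6-bromo-5,7-dihydroxy-3,2',5'-trimethoxyflavone | COc1ccc(OC)c(-c2oc3cc(O)c(Br)c(O)c3c(=O)c2OC)c1 | intermediate
9 | 6,8-dibromo-5,7-dihydroxy-3,2',5'-trimethoxyflavone | COc1ccc(OC)c(-c2oc3c(Br)c(O)c(Br)c(O)c3c(=O)c2OC)c1 | intermediate
10 | sodium methoxide | C[O-].[Na+] | starting material
11 | 8-bromo-5,7-dihydroxy-3,6,2',5'-tetramethoxyflavone | COc1ccc(OC)c(-c2oc3c(Br)c(O)c(OC)c(O)c3c(=O)c2OC)c1 | intermediate
12 | 5,7-dihydroxy-3,6,8,2',5'-pentamethoxyflavone | COc1ccc(OC)c(-c2oc3c(OC)c(O)c(OC)c(O)c3c(=O)c2OC)c1 | intermediate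
13 | grantioidinin (5-hydroxy-3,6,7,8,2',5'-hexamethoxyflavone) | COc1ccc(OC)c(-c2oc3c(OC)c(OC)c(OC)c(O)c3c(=O)c2OC)c1 | target

**Count**

Total steps: 5. Longest linear sequence: 5 steps (from 1 and 2 to 13).

**Steps most likely to fail**

Step 2 (thermal ring C formation). At 240 °C the α-methoxy keto ester may fragment, or close in the Pechmann sense through attack of a ring carbon on the ketone carbonyl, faster than it acylates phloroglucinol in the chromone sense. The fallback sets out from 5 and 2 and returns at 7, building ring C under base from a preformed aryl ketone. Hoesch acylation of 5 with methoxyacetonitrile (ZnCl2, HCl gas, Et2O, 0 °C) should give 2-methoxy-1-(2,4,6-trihydroxyphenyl)ethan-1-iminium chloride F1, which boiling water hydrolyses to 2-methoxy-1-(2,4,6-trihydroxyphenyl)ethan-1-one F2. Separately, 2 and 2,5-dimethoxybenzoic acid (pyridine, CH2Cl2) give 2,5-dimethoxybenzoic anhydride F3. Allan–Robinson condensation of F2 with F3 and Et3N at 160–170 °C should give the 7-O-aroylated flavone 2-(2,5-dimethoxyphenyl)-5-hydroxy-3-methoxy-4-oxo-4H-chromen-7-yl 2,5-dimethoxybenzoate F4, and KOH in aqueous ethanol cleaves the ester to 7.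

Step 4 (twofold methoxylation). Protodebromination of the electron-rich diphenoxide may outrun C–O coupling, the exchange may stall after one bromine, or base may degrade ring C during the long heating. The fallback sets out from 9 and returns at 12, replacing the anionic copper chemistry by palladium catalysis on a neutral substrate. Benzylation of both phenols (BnBr, K2CO3, DMF, 60 °C) gives 5,7-bis(benzyloxy)-6,8-dibromo-3,2',5'-trimethoxyflavone F5. Palladium-catalysed C–O cross-coupling with methanol (Pd2(dba)3, tBuBrettPhos, Cs2CO3, MeOH, toluene, 80 °C) should give 5,7-bis(benzyloxy)-3,6,8,2',5'-pentamethoxyflavone F6. Hydrogenolysis (H2, Pd/C, EtOAc) then frees both phenols and rejoins the route at 12.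

Step 5 (mono-O-methylation). Alkylation may run on to the chelated 5-OH, or may be sluggish at O7, which is flanked by two methoxy groups, so that a mixture results. The fallback sets out from 12 and returns at 13, giving up selective alkylation for selective dealkylation. Exhaustive methylation (Me2SO4 in excess, K2CO3, acetone, reflux) gives 3,5,6,7,8,2',5'-heptamethoxyflavone F7. BCl3 (1.1 equiv, CH2Cl2, −78 → 0 °C) binds between the C4 carbonyl and O5, and chloride should remove only that methyl group, giving 13.

**Further compounds**

F1 | step 2 | 2-methoxy-1-(2,4,6-trihydroxyphenyl)ethan-1-iminium chloride | COCC(=[NH2+])c1c(O)cc(O)cc1O.[Cl-]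
F2 | step 2 | 2-methoxy-1-(2,4,6-trihydroxyphenyl)ethan-1-one | COCC(=O)c1c(O)cc(O)cc1O
F3 | step 2 | 2,5-dimethoxybenzoic anhydride | COc1ccc(OC)c(C(=O)OC(=O)c2cc(OC)ccc2OC)c1
F4 | step 2 | 2-(2,5-dimethoxyphenyl)-5-hydroxy-3-methoxy-4-oxo-4H-chromen-7-yl 2,5-dimethoxybenzoate | COc1ccc(OC)c(-c2oc3cc(OC(=O)c4cc(OC)ccc4OC)cc(O)c3c(=O)c2OC)c1
F5 | step 4 | 5,7-bis(benzyloxy)-6,8-dibromo-3,2',5'-trimethoxyflavone | COc1ccc(OC)c(-c2oc3c(Br)c(OCc4ccccc4)c(Br)c(OCc4ccccc4)c3c(=O)c2OC)c1
F6 | step 4 | 5,7-bis(benzyloxy)-3,6,8,2',5'-pentamethoxyflavone | COc1ccc(OC)c(-c2oc3c(OC)c(OCc4ccccc4)c(OC)c(OCc4ccccc4)c3c(=O)c2OC)c1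
F7 | step 5 | 3,5,6,7,8,2',5'-heptamethoxyflavone | COc1ccc(OC)c(-c2oc3c(OC)c(OC)c(OC)c(OC)c3c(=O)c2OC)c1
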